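**Retrosynthetic overview**

- The target is a 2,4-trans-4-arylflavan (upper unit, 2S,4S) bonded from its C-4 to C-6 of an all-cis flavan-3,4-diol (lower unit, 2R,3R,4R). Both units have the same 7,8,4'-trioxygenated 2-arylchroman skeleton with the same spatial arrangement at C-2, so both are cut back to one enantioenriched aryl propargyl ether 10.
- Enabling feature: upper C-4 is a methine bonded to two arene carbons that each lie ortho/para to oxygen (upper C-4a: ortho to O-1, para to O-7; lower C-6: ortho to O-7, para to O-1). C-4 can therefore be the terminal alkyne carbon of 10 and be hydroarylated twice.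
- Key disconnections: upper C-4–C-4a (closure of the upper pyran ring) and upper C-4–lower C-6, both in one operation; O-1–C-2 of each unit by asymmetric propargylic etherification; the lower 3,4-diol by Woodward cis-hydroxylation of the flav-3-ene made from the same ether.
- Ring order: the four benzene rings come from commercial materials; the lower pyran ring is closed in step 7; the upper pyran ring is closed last, in step 9. The end game is deacylation and hydrogenolysis.

Key step: step 9

Assumption: flavonoid numbering is used for each unit (O-1, C-2, C-3, C-4, C-4a … C-8a; "upper" = 3-deoxyflavan unit, "lower" = flavan-3,4-diol unit). In step 6 the (R,R)-ligand is taken to give the S ether; if the sense of induction proves opposite, the (S,S)-ligand is used.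

**Route**

Step 1
Reactants: 1 2,3-dihydroxybenzaldehyde
Product: 2 2,3-bis(benzyloxy)benzaldehyde
Conditions: BnBr, K2CO3, DMF, 60 °C
Reagents that add atoms: benzyl bromide, BrCc1ccccc1
Why: Williamson etherification of both phenols, the chelated 2-OH included under warm DMF conditions.

Step 2
Reactants: 2 2,3-bis(benzyloxy)benzaldehyde
Product: 4 2,3-bis(benzyloxy)phenol, via aryl formate 3 (not isolated)
Conditions: mCPBA, CH2Cl2, rt; then K2CO3 (cat.), MeOH, rt
Reagents that add atoms: mCPBA, OOC(=O)c1cccc(Cl)c1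
Why: Baeyer–Villiger (Dakin-type) oxidation in which the electron-rich ortho-alkoxyaryl group migrates, followed by methanolysis of the formate.

Step 3
Reactants: 5 4-hydroxybenzaldehyde
Product: 6 4-formylphenyl pivalate
Conditions: PivCl, Et3N, DMAP (cat.), CH2Cl2, 0 °C to rt
Reagents that add atoms: pivaloyl chloride, CC(C)(C)C(Cl)=O
Why: Phenol acylation; the hindered, electron-withdrawing pivalate is chosen so that the later C-2–O benzylic bonds resist acid ionisation.

Step 4
Reactants: 6 4-formylphenyl pivalate; 7 ethynylmagnesium bromide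
Product: 8 rac-4-(1-hydroxyprop-2-yn-1-yl)phenyl pivalate
Conditions: THF, −78 to −20 °C; aq. NH4Cl
Reagents that add atoms: none
Why: Grignard 1,2-addition to the aldehyde, which is far faster than attack on the hindered aryl pivalate at low temperature; the racemate is sufficient because step 6 is enantioconvergent.

Step 5
Reactants: 8 rac-4-(1-hydroxyprop-2-yn-1-yl)phenyl pivalate
Product: 9 rac-4-(1-acetoxyprop-2-yn-1-yl)phenyl pivalate
Conditions: Ac2O, pyridine, DMAP (cat.), CH2Cl2, 0 °C to rt
Reagents that add atoms: acetic anhydride, CC(=O)OC(C)=O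
Why: Standard acetylation to install the leaving group for copper-catalysed propargylic substitution.

Step 6
Reactants: 9 rac-4-(1-acetoxyprop-2-yn-1-yl)phenyl pivalate; 4 2,3-bis(benzyloxy)phenol
Product: 10 4-[(1S)-1-[2,3-bis(benzyloxy)phenoxy]prop-2-yn-1-yl]phenyl pivalate
Conditions: Cu(OTf)·½C6H6 (5 mol%), (R,R)-Ph-pybox (6 mol%), i-Pr2NEt, MeOH, −20 °C
Reagents that add atoms: none
Why: Copper-catalysed enantioselective propargylic etherification, in which both enantiomers of 9 converge on one copper allenylidene and the chiral pybox ligand controls the face of phenoxide attack at the γ-carbon, setting the centre that becomes C-2 of both flavan units (the phenoxide should outcompete the solvent).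

Step 7
Reactants: 10 4-[(1S)-1-[2,3-bis(benzyloxy)phenoxy]prop-2-yn-1-yl]phenyl pivalate
Product: 11 4-[(2S)-7,8-bis(benzyloxy)-2H-chromen-2-yl]phenyl pivalate
Conditions: Ph3PAuNTf2 (2 mol%), CH2Cl2, rt, dark
Reagents that add atoms: none
Why: Gold(I)-catalysed 6-endo-dig intramolecular hydroarylation of an aryl propargyl ether at the only free ortho carbon (para to a benzyloxy group), a direct Friedel–Crafts-type path that does not touch the C-2 stereocentre.

Step 8
Reactants: 11 4-[(2S)-7,8-bis(benzyloxy)-2H-chromen-2-yl]phenyl pivalate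
Product: 14 (2R,3S,4R)-7,8-bis(benzyloxy)-2-[4-(pivaloyloxy)phenyl]chromane-3,4-diyl diacetate, via trans-iodoacetate 12 (not isolated), via cis-hydroxy acetate 13 (not isolated)
Conditions: I2, AgOAc, AcOH, rt; then H2O, 90 °C; then Ac2O, pyridine, DMAP (cat.), rt
Reagents that add atoms: silver acetate, CC(=O)[O-].[Ag+]; water, O; acetic anhydride, CC(=O)OC(C)=O
Why: Woodward cis-hydroxylation, in which iodine adds to C-3 anti to the C-2 aryl group, acetate adds to benzylic C-4, the acetoxy group displaces iodide at C-3 with inversion to give a cis-fused dioxolanylium ion on the aryl face, and water opens it, so that both oxygens end up syn to the C-2 aryl (the face opposite to that of osmylation) before acetylation gives the 2,3-cis-3,4-cis diacetate.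

Step 9
Reactants: 10 4-[(1S)-1-[2,3-bis(benzyloxy)phenoxy]prop-2-yn-1-yl]phenyl pivalate; 14 (2R,3S,4R)-7,8-bis(benzyloxy)-2-[4-(pivaloyloxy)phenyl]chromane-3,4-diyl diacetate
Product: 15 (2R,3S,4R)-7,8-bis(benzyloxy)-6-[(2S,4R)-7,8-bis(benzyloxy)-2-[4-(pivaloyloxy)phenyl]chroman-4-yl]-2-[4-(pivaloyloxy)phenyl]chromane-3,4-diyl diacetate, via (S)-flav-3-ene 11 (not isolated)
Conditions: Ph3PAuNTf2 (2 mol%), CH2Cl2, rt; then this solution added slowly to 14 (2.5 equiv), HNTf2 (10 mol%), 4 Å MS, CH2Cl2, −45 °C; Et3N quench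
Reagents that add atoms: none
Why: Gold(I) activates the terminal alkyne of 10, the free ortho carbon of the aryl ether (future C-4a) attacks the terminal alkyne carbon and protodeauration gives flav-3-ene 11; HNTf2 then protonates C-3 to give the flavan-4-yl cation (stabilised by O-1 and the 7-benzyloxy group), which is captured by C-6 of 14, so the terminal alkyne carbon is hydroarylated twice and becomes C-4. The closest known reaction types are the gold-catalysed cycloisomerisation of aryl propargyl ethers to 2H-chromenes and the acid-mediated arylation of flav-3-enes or flavan-4-ols to 4-arylflavans, here run in one flask. The upper pyran ring closes by 6-endo-dig hydroarylation (C-4–C-4a bond). The new stereocentre C-4 is controlled by C-2: the cation adopts a half-chair with the 2-aryl group equatorial and the arene adds pseudo-axially under kinetic control at low temperature, which should give the 2,4-trans isomer, while the stereocentres of 14 are spectators. The step needs site selectivity for C-6 of 14 (ortho to 7-OBn and para to O-1, whereas C-5 is not activated), chemoselectivity against cationic self-condensation (secured by slow addition of 11 to excess, recoverable 14), inertness of the C-4 acetate of 14 (the cis 3-acetate gives no anchimeric assistance and destabilises the cation) and retention at C-2 (the electron-poor 4-pivaloyloxyphenyl groups disfavour C-2–O ionisation). Because both partners derive from the same enantioenriched 10, the minor enantiomers should end up largely in a separable diastereomer.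

Step 10
Reactants: 15 (2R,3S,4R)-7,8-bis(benzyloxy)-6-[(2S,4R)-7,8-bis(benzyloxy)-2-[4-(pivaloyloxy)phenyl]chroman-4-yl]-2-[4-(pivaloyloxy)phenyl]chromane-3,4-diyl diacetate
Product: 16 (2R,3R,4R)-7,8-bis(benzyloxy)-6-[(2S,4R)-7,8-bis(benzyloxy)-2-(4-hydroxyphenyl)chroman-4-yl]-2-(4-hydroxyphenyl)chromane-3,4-diol
Conditions: K2CO3, MeOH/THF, rt, Ar
Reagents that add atoms: none
Why: Base-mediated transesterification removes both acetates and both aryl pivalates while the catechols stay benzylated, and the short, cold exposure should not open the chroman rings through quinone methides.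

Step 11
Reactants: 16 (2R,3R,4R)-7,8-bis(benzyloxy)-6-[(2S,4R)-7,8-bis(benzyloxy)-2-(4-hydroxyphenyl)chroman-4-yl]-2-(4-hydroxyphenyl)chromane-3,4-diol
Product: 17 (2R,3R,4R)-6-[(2S,4S)-7,8-dihydroxy-2-(4-hydroxyphenyl)chroman-4-yl]-2-(4-hydroxyphenyl)chromane-3,4,7,8-tetrol (CNP0209379.1)
Conditions: H2 (1 atm), Pd(OH)2/C, THF/MeOH, rt, neutral, short reaction time
Reagents that add atoms: none
Why: Hydrogenolysis of the four aryl benzyl ethers, which under neutral conditions should be much faster than cleavage of the free benzylic 4-OH or of the cyclic benzylic C-2–O bonds (the acetates were removed first because a benzylic acetate would be hydrogenolysed).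

**Compound list**

1 | 2,3-dihydroxybenzaldehyde | O=Cc1cccc(O)c1O | starting material
2 | 2,3-bis(benzyloxy)benzaldehyde | O=Cc1cccc(OCc2ccccc2)c1OCc1ccccc1 | intermediate
3 | 2,3-bis(benzyloxy)phenyl formate | O=COc1cccc(OCc2ccccc2)c1OCc1ccccc1 | intermediate (not isolated)
4 | 2,3-bis(benzyloxy)phenol | Oc1cccc(OCc2ccccc2)c1OCc1ccccc1 | intermediate
5 | 4-hydroxybenzaldehyde | O=Cc1ccc(O)cc1 | starting material
6 | 4-formylphenyl pivalate | CC(C)(C)C(=O)Oc1ccc(C=O)cc1 | intermediate
7 | ethynylmagnesium bromide | C#C[Mg]Br | starting material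
8 | rac-4-(1-hydroxyprop-2-yn-1-yl)phenyl pivalate | C#CC(O)c1ccc(OC(=O)C(C)(C)C)cc1 | intermediate
9 | rac-4-(1-acetoxyprop-2-yn-1-yl)phenyl pivalate | C#CC(OC(C)=O)c1ccc(OC(=O)C(C)(C)C)cc1 | intermediate
10 | 4-[(1S)-1-[2,3-bis(benzyloxy)phenoxy]prop-2-yn-1-yl]phenyl pivalate | C#C[C@H](Oc1cccc(OCc2ccccc2)c1OCc1ccccc1)c1ccc(OC(=O)C(C)(C)C)cc1 | intermediate
11 | 4-[(2S)-7,8-bis(benzyloxy)-2H-chromen-2-yl]phenyl pivalate ((S)-flav-3-ene) | CC(C)(C)C(=O)Oc1ccc([C@@H]2C=Cc3ccc(OCc4ccccc4)c(OCc4ccccc4)c3O2)cc1 | intermediate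
12 | (2R,3R,4R)-4-acetoxy-7,8-bis(benzyloxy)-3-iodo-2-[4-(pivaloyloxy)phenyl]chromane (iodine anti to the 2-aryl group, acetoxy syn to it) | c1cc2c(c(OCc3ccccc3)c1OCc1ccccc1)O[C@H](c1ccc(OC(=O)C(C)(C)C)cc1)[C@@H](I)[C@@H]2OC(C)=O | intermediate (not isolated)
13 | (2R,3R,4R)-3-acetoxy-7,8-bis(benzyloxy)-4-hydroxy-2-[4-(pivaloyloxy)phenyl]chromane (all-cis; its 4-O-acetyl regioisomer may accompany it and converges on 14) | c1cc2c(c(OCc3ccccc3)c1OCc1ccccc1)O[C@H](c1ccc(OC(=O)C(C)(C)C)cc1)[C@H](OC(C)=O)[C@@H]2O | intermediate (not isolated)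
14 | (2R,3S,4R)-7,8-bis(benzyloxy)-2-[4-(pivaloyloxy)phenyl]chromane-3,4-diyl diacetate (2,3-cis-3,4-cis) | c1cc2c(c(OCc3ccccc3)c1OCc1ccccc1)O[C@H](c1ccc(OC(=O)C(C)(C)C)cc1)[C@H](OC(C)=O)[C@@H]2OC(C)=O | intermediate
15 | (2R,3S,4R)-7,8-bis(benzyloxy)-6-[(2S,4R)-7,8-bis(benzyloxy)-2-[4-(pivaloyloxy)phenyl]chroman-4-yl]-2-[4-(pivaloyloxy)phenyl]chromane-3,4-diyl diacetate (upper unit 2,4-trans) | CC(C)(C)C(=O)Oc1ccc([C@@H]2C[C@@H](c3cc4c(c(OCc5ccccc5)c3OCc3ccccc3)O[C@H](c3ccc(OC(=O)C(C)(C)C)cc3)[C@H](OC(C)=O)[C@@H]4OC(C)=O)c3ccc(OCc5ccccc5)c(OCc5ccccc5)c3O2)cc1 | intermediate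
16 | (2R,3R,4R)-7,8-bis(benzyloxy)-6-[(2S,4R)-7,8-bis(benzyloxy)-2-(4-hydroxyphenyl)chroman-4-yl]-2-(4-hydroxyphenyl)chromane-3,4-diol | Oc1ccc([C@@H]2C[C@@H](c3cc4c(c(OCc5ccccc5)c3OCc3ccccc3)O[C@H](c3ccc(O)cc3)[C@H](O)[C@@H]4O)c3ccc(OCc5ccccc5)c(OCc5ccccc5)c3O2)cc1 | intermediate
17 | (2R,3R,4R)-6-[(2S,4S)-7,8-dihydroxy-2-(4-hydroxyphenyl)chroman-4-yl]-2-(4-hydroxyphenyl)chromane-3,4,7,8-tetrol (CNP0209379.1) | Oc1ccc([C@@H]2C[C@@H](c3cc4c(c(O)c3O)O[C@H](c3ccc(O)cc3)[C@H](O)[C@@H]4O)c3ccc(O)c(O)c3O2)cc1 | target

Total step count: 11 steps.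
Longest linear sequence: 9 steps (5 → 6 → 8 → 9 → 10 → 11 → 14 → 15 → 16 → 17; steps 3 to 11).

**Steps most likely to fail**

1. Step 9. The flavan-4-yl cation may be captured by the flav-3-ene, by 10 or by the upper A-ring of the product instead of C-6 of 14 (cationic oligomerisation). It may also take a hydride from C-2 of the flav-3-ene (disproportionation), the acid may ionise the C-4 acetate of 14, or reversible C-4 ionisation may erode the kinetic 2,4-trans control. Fallback: the two events are separated and a discrete C-4 leaving group is used, as in classical flavan-4-yl ether couplings. The fallback sets out from 11: camphorsulfonic acid (cat.) in MeOH/CH2Cl2 at 0 °C adds methanol across C-3=C-4 to give 4-[(2S)-7,8-bis(benzyloxy)-4-methoxychroman-2-yl]phenyl pivalate F1 (both C-4 epimers are usable). F1 is then ionised with TMSOTf in CH2Cl2 at −78 °C in the presence of 14 (3 equiv), with no alkene present, and pseudo-axial capture should again give the 2,4-trans product. The fallback comes back to the route at 15.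

2. Step 8. Iodine may substitute the electron-rich A-ring at C-6 or oxidise the flav-3-ene to a flavylium ion, or the benzylic cation may leak so that neighbouring-group closure does not take place cleanly on the aryl face (poor facial fidelity). Fallback: osmylation followed by inversion at both carbinol centres, setting out from 11.
   - OsO4 (cat.), NMO, acetone/water should give the diol with both hydroxyls anti to the aryl group, (2R,3S,4S)-7,8-bis(benzyloxy)-2-[4-(pivaloyloxy)phenyl]chromane-3,4-diol F2.
   - SOCl2, Et3N, CH2Cl2, 0 °C gives its 3,4-cyclic sulfite F3 (sulfur epimers).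
   - CsOAc, DMF, 70 °C opens the sulfite at benzylic C-4 with inversion; acidic aqueous work-up gives the 3-hydroxy-4-acetate F4 (3-OH anti, 4-OAc syn to the aryl group).
   - Dess–Martin periodinane gives the 3-ketone F5.
   - L-Selectride, THF, −78 °C delivers hydride to the face away from the substituents and should give the all-cis 3-hydroxy-4-acetate F6.
   - Ac2O/pyridine then gives 14, where the fallback comes back to the route.

3. Step 6. The enantioselectivity may be insufficient, the electron-rich phenol may be propargylated at carbon, or the solvent may capture the copper allenylidene. Fallback: the stereocentre is set by asymmetric alkynylation and transferred by SN2 displacement, setting out from 6. Zinc/ProPhenol-catalysed addition of trimethylsilylacetylene (Me2Zn, toluene) should give 4-[(1S)-1-hydroxy-3-(trimethylsilyl)prop-2-yn-1-yl]phenyl pivalate F7. Buffered desilylation (TBAF/AcOH, THF, 0 °C) gives 4-[(1R)-1-hydroxyprop-2-yn-1-yl]phenyl pivalate F8. Mitsunobu etherification with phenol 4 (PPh3, DIAD, toluene, 0 °C) proceeds with inversion, helped by the electron-poor aryl group that suppresses SN1 leakage. The fallback comes back to the route at 10.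

**Further compounds**

F1 | step 9 | 4-[(2S)-7,8-bis(benzyloxy)-4-methoxychroman-2-yl]phenyl pivalate (C-4 epimers) | CC(C)(C)C(=O)Oc1ccc([C@@H]2CC(OC)c3ccc(OCc4ccccc4)c(OCc4ccccc4)c3O2)cc1
F2 | step 8 | (2R,3S,4S)-7,8-bis(benzyloxy)-2-[4-(pivaloyloxy)phenyl]chromane-3,4-diol (both OH anti to the 2-aryl group) | c1cc2c(c(OCc3ccccc3)c1OCc1ccccc1)O[C@H](c1ccc(OC(=O)C(C)(C)C)cc1)[C@@H](O)[C@H]2O
F3 | step 8 | 3,4-cyclic sulfite of F2 (sulfur epimers) | c1cc2c(c(OCc3ccccc3)c1OCc1ccccc1)O[C@H](c1ccc(OC(=O)C(C)(C)C)cc1)[C@H]1OS(=O)O[C@@H]21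
F4 | step 8 | (2R,3R,4R)-4-acetoxy-7,8-bis(benzyloxy)-3-hydroxy-2-[4-(pivaloyloxy)phenyl]chromane (3-OH anti, 4-OAc syn to the 2-aryl group) | c1cc2c(c(OCc3ccccc3)c1OCc1ccccc1)O[C@H](c1ccc(OC(=O)C(C)(C)C)cc1)[C@@H](O)[C@@H]2OC(C)=O
F5 | step 8 | (2R,4R)-4-acetoxy-7,8-bis(benzyloxy)-2-[4-(pivaloyloxy)phenyl]chroman-3-one | c1cc2c(c(OCc3ccccc3)c1OCc1ccccc1)O[C@H](c1ccc(OC(=O)C(C)(C)C)cc1)C(=O)[C@@H]2OC(C)=O
F6 | step 8 | (2R,3S,4R)-4-acetoxy-7,8-bis(benzyloxy)-3-hydroxy-2-[4-(pivaloyloxy)phenyl]chromane (all-cis) | c1cc2c(c(OCc3ccccc3)c1OCc1ccccc1)O[C@H](c1ccc(OC(=O)C(C)(C)C)cc1)[C@H](O)[C@@H]2OC(C)=O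
F7 | step 6 | 4-[(1S)-1-hydroxy-3-(trimethylsilyl)prop-2-yn-1-yl]phenyl pivalate | C[Si](C)(C)C#C[C@@H](O)c1ccc(OC(=O)C(C)(C)C)cc1
F8 | step 6 | 4-[(1R)-1-hydroxyprop-2-yn-1-yl]phenyl pivalate | C#C[C@@H](O)c1ccc(OC(=O)C(C)(C)C)cc1
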